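The trap in this flask is to read hours across charges: 5.0 h at 0.050 M of G is not a longer version of the violet run at 0.10 M.

| flask | G | Q | remark | time |
|---|---|---|---|---|
| amber | 0.034 M | 1.2 equiv | run made earlier |  |
| violet | 0.10 M | 1.2 equiv | run made earlier |  |
| Tuesday's | 0.050 M | 1.20 equiv |  | 5.0 h |
| Wednesday's | 0.050 M | 2.50 equiv |  | 5.0 h |
| Thursday's | 0.050 M | 5.00 equiv |  | 5.0 h |

| run | time / min | Z / % |
|---|---|---|
| amber | 10.0 | 0.1 |
| amber | 25.0 | 1.1 |
| amber | 50.0 | 2.4 |
| amber | 80.0 | 4.0 |
| amber | 120 | 5.4 |
| violet | 10.0 | 1.5 |
| violet | 25.0 | 3.6 |
| violet | 50.0 | 7.0 |
| violet | 80.0 | 9.9 |
| violet | 120 | 14.0 |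

(each reading ± 0.3 percentage points)

- amount of Z at the end, in percent of the G charged for Tuesday's, Wednesday's, Thursday's, in this order
- the shape of the row from first to last (falls, then rises / falls all the way / rises all the way / hardly changes / rises, then falls)

- the earlier runs were read with a standard deviation of 0.3 percentage points
- "hardly changes" means that all values lie within two and a half points (for a concentration: within two and a half percent of the largest)

Both earlier runs used the same equivalents, and their readings agree with a total order near two, so we put amber and Tuesday's flask, which has those equivalents too, on violet's clock. Tuesday's flask will have run 150 min of violet time, meaning its time multiplied by its G charge over violet's G charge. As a check, amber's last reading of 5.4% falls at 40.8 min of violet time, and there violet reads between 3.6% and 7.0%.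

Replacing violet's curve by its mean slope and carrying it to 150 min gives 17.5% of the charge as Z. But violet's readings bend: their slope after 50.0 min is lower than the mean slope. Continuing from the last reading on that late slope gives 17.0%, and this is our figure for Tuesday's flask. For Wednesday's and Thursday's the clock gives no figure, because no earlier run varied Q; we expect a rise if Q enters the rate. The G charge should stay untouched, so that all three flasks share 150 min and differ in Q.

The forecast gives 17.1%, 32.5% and 55%, a row that rises all the way, on the ground that “First order in each is the natural assumption”.

The flasks give 14.8%, 20.2% and 26.3%; the row rises all the way.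

    Z ⇌ J (K = 0.730, k = 0.160 h⁻¹)
    G + Q → Z, rate k2*[G]^1.5*[Q]^0.5 (k = 0.880 L mol⁻¹ h⁻¹)

Tuesday's Z stands below our figure by 2.2 percentage points. Violet time counts the making of Z, but Z goes to J in plain hours, and Tuesday's flask took 300 min, twice its 150 min of violet time. Without that conversion, Tuesday's Z is 19.6%, which closes 5.6% of what separates it from the full charge. Thursday's flask has the same 150 min, and two things act together on its Z: the conversion costs it 8.8 points, and the time given holds Z at 26.3% against 52.7% after ten times as long.

All runs are simulated from invented constants, and the scatter is random.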